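The target is cut back to an acyclic chiral-pool aldehyde plus methyl vinyl ketone. The feature used is that ring C1–C6 hangs by its CH carbon C1 on the tertiary carbinol C7, and that C4 (CMeCl) sits across the ring from C1: C7 and everything attached to it outside the ring is (R)-linalool, the two vinyl carbons of linalool end up as C1 and C6, and the enone supplies C2–C5. A single amine-catalysed Michael/aldol annulation makes C1–C2 and C5=C6, closes the six-membered ring and fixes C1, and its C5=C6 alkene later tells the two ring arms apart. The precursor is the β-triethylsilyloxy aldehyde 5, made from linalool in three steps.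

Key step: step 4

Numbering used throughout (that of the target): ring C1 (CH bearing the side chain), C2, C3, C4 (CMeCl), C5 (CHBr), C6; chain C7 (ring-bound carbinol), C8, C9, C10 (CHOH), C11 (isopropenyl carbon).
Assumption: (R)-(−)-linalool of high enantiomeric purity, (R)-α,α-diphenylprolinol trimethylsilyl ether and the D-fructose-derived epoxidation ketone are bought; the C7 oxygen stays silylated to the last step because a free C7 hydroxyl could add to C4 when the ring epoxide is opened.

Step 1
Reactants: 1 (R)-linalool
Product: 2 (3R)-3,7-dimethyl-3-(triethylsilyloxy)octa-1,6-diene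
Conditions: TESOTf, 2,6-lutidine, CH2Cl2, −78 °C to 0 °C
Reagents that add atoms: triethylsilyl trifluoromethanesulfonate, CC[Si](CC)(CC)OS(=O)(=O)C(F)(F)F
Why: O-silylation of the hindered tertiary allylic alcohol with a silyl triflate and a hindered pyridine base is standard, does not touch the C7 stereocentre and gives an ether that later blocks retro-aldol cleavage of the β-oxy aldehyde.

Step 2
Reactants: 2 (3R)-3,7-dimethyl-3-(triethylsilyloxy)octa-1,6-diene
Product: 4 (3R)-3,7-dimethyl-3-(triethylsilyloxy)oct-6-en-1-ol, via alkylborane 3 (not isolated)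
Conditions: 9-BBN, THF, 0 °C to rt; then NaOH, H2O2, H2O, 0 °C to rt
Reagents that add atoms: hydrogen peroxide, OO
Why: Brown hydroboration–oxidation with the bulky dialkylborane 9-BBN places boron on the terminal carbon of the monosubstituted vinyl group far faster than it attacks the trisubstituted C10=C11 alkene, and alkaline peroxide then replaces boron by hydroxyl without affecting C7.

Step 3
Reactants: 4 (3R)-3,7-dimethyl-3-(triethylsilyloxy)oct-6-en-1-ol
Product: 5 (3R)-3,7-dimethyl-3-(triethylsilyloxy)oct-6-enal
Conditions: Dess–Martin periodinane, CH2Cl2, 0 °C to rt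
Reagents that add atoms: none
Why: Dess–Martin oxidation turns the primary alcohol into the aldehyde under non-basic conditions that should not trigger β-elimination of the silyloxy group and leave the alkene and C7 untouched.

Step 4
Reactants: 5 (3R)-3,7-dimethyl-3-(triethylsilyloxy)oct-6-enal; 6 methyl vinyl ketone
Product: 9 (4S)-4-[(2R)-6-methyl-2-(triethylsilyloxy)hept-5-en-2-yl]cyclohex-2-en-1-one, via keto aldehyde 7 (not isolated), via ketol 8 (not isolated)
Conditions: (R)-α,α-diphenylprolinol trimethylsilyl ether (10 mol %), ethyl 3,4-dihydroxybenzoate (20 mol %), neat, 4 °C; then removal of excess 6 under vacuum, LiOH (cat.), i-PrOH, rt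
Reagents that add atoms: none
Why: The secondary amine condenses with 5 to the E-enamine, whose α-carbon (C1) adds to the β-carbon of 6 on the face left open by the diphenyl(silyloxy)methyl group, and hydrolysis releases keto aldehyde 7 and the catalyst; the catechol ester only activates the enone by hydrogen bonding, so no strong acid is present to expel the β-silyloxy group. The closest known reaction type is the diarylprolinol silyl ether-catalysed Michael addition of aldehydes to vinyl ketones followed by base-mediated aldol condensation to 4-substituted cyclohex-2-enones, a catalytic asymmetric Robinson-type annulation. The ring closes by a 6-(enolexo)-exo-trig aldol addition of the methyl ketone enolate carbon (C5) to the aldehyde carbon (C6) to give ketol 8, and E1cB loss of water gives the conjugated C5=C6 alkene. The only new stereocentre, C1, is set by the catalyst: with the (R)-configured amine the shielding model for these catalysts predicts the (2R) adduct 7, which is (4S) in enone 9, while the fixed quaternary centre C7 is a spectator that can only reinforce or weaken this preference. The step needs facial selectivity at the enamine carbon and chemoselectivity for cross-Michael addition over self-aldol reaction and β-elimination; the first rests on the bulky group of the catalyst, the second on the fully substituted β-carbon C7 (which slows self-condensation), the tertiary silyl ether and the low temperature. The cyclisation is regiochemically unambiguous because only the methyl ketone enolate can reach the aldehyde through a six-membered transition state, and a catalytic amount of LiOH is meant to limit epimerisation at C1 before the aldehyde is consumed.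

Step 5
Reactants: 9 (4S)-4-[(2R)-6-methyl-2-(triethylsilyloxy)hept-5-en-2-yl]cyclohex-2-en-1-one
Product: 10 (4S)-4-{(2R)-4-[(2R)-3,3-dimethyloxiran-2-yl]-2-(triethylsilyloxy)butan-2-yl}cyclohex-2-en-1-one
Conditions: D-fructose-derived Shi ketone (30 mol %), KHSO5 (as 2KHSO5·KHSO4·K2SO4), K2CO3, Bu4NHSO4 (cat.), MeCN/dimethoxymethane/aq. Na2B4O7 buffer, 0 °C
Reagents that add atoms: potassium peroxymonosulfate, [K+].[O-]S(=O)(=O)OO
Why: Shi asymmetric epoxidation uses an electrophilic chiral dioxirane, so it takes the electron-rich trisubstituted C10=C11 alkene and leaves the electron-poor enone alkene alone, and the spiro transition state of the D-fructose-derived ketone should deliver oxygen to the face that makes C10 (R), as it does for other 2-methylalk-2-enes.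

Step 6
Reactants: 10 (4S)-4-{(2R)-4-[(2R)-3,3-dimethyloxiran-2-yl]-2-(triethylsilyloxy)butan-2-yl}cyclohex-2-en-1-one
Product: 12 (4S)-4-{(2R)-4-[(2R)-3,3-dimethyloxiran-2-yl]-2-(triethylsilyloxy)butan-2-yl}cyclohex-1-en-1-yl trifluoromethanesulfonate, via lithium enolate 11 (not isolated)
Conditions: LiBH(s-Bu)3, THF, −78 °C; then PhNTf2, −78 °C to 0 °C
Reagents that add atoms: N-phenylbis(trifluoromethanesulfonimide), O=S(=O)(N(c1ccccc1)S(=O)(=O)C(F)(F)F)C(F)(F)F
Why: Conjugate hydride addition of the hindered borohydride to the β-unsubstituted cyclohexenone gives the C4=C5 lithium enolate regiospecifically, and O-triflation in the same flask without a proton source fixes that alkene position, so C1 stays a stereocentre although it would cease to be one in the saturated ketone.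

Step 7
Reactants: 12 (4S)-4-{(2R)-4-[(2R)-3,3-dimethyloxiran-2-yl]-2-(triethylsilyloxy)butan-2-yl}cyclohex-1-en-1-yl trifluoromethanesulfonate
Product: 13 triethyl({(2R)-4-[(2R)-3,3-dimethyloxiran-2-yl]-2-[(1S)-4-methylcyclohex-3-en-1-yl]butan-2-yl}oxy)silane
Conditions: MeMgBr, Fe(acac)3 [iron tris(acetylacetonate), 5 mol %], THF/NMP, −30 °C
Reagents that add atoms: methylmagnesium bromide, C[Mg]Br
Why: Iron-catalysed cross-coupling of an alkenyl triflate with a methyl Grignard reagent (Kumada-type) is complete within minutes at low temperature, puts the methyl group on the carbon that carried the triflate and so keeps the C4=C5 position, and is too fast for the Grignard reagent to open the hindered epoxide.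

Step 8
Reactants: 13 triethyl({(2R)-4-[(2R)-3,3-dimethyloxiran-2-yl]-2-[(1S)-4-methylcyclohex-3-en-1-yl]butan-2-yl}oxy)silane
Product: 15 (3R,6R)-2-methyl-6-[(1S)-4-methylcyclohex-3-en-1-yl]-6-(triethylsilyloxy)hept-1-en-3-ol, via aluminium alkoxide 14 (not isolated)
Conditions: Et2AlCl, lithium 2,2,6,6-tetramethylpiperidide (from 2,2,6,6-tetramethylpiperidine and n-BuLi), toluene, 0 °C to rt; aqueous work-up
Reagents that add atoms: none
Why: The aluminium amide isomerises a trisubstituted epoxide to an allylic alcohol by a cyclic syn-elimination in which aluminium holds the oxygen and the amide takes a proton from the less hindered methyl group, so the isopropenyl carbinol forms regioselectively and the C10–O bond, and with it the (R) configuration, is not touched.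

Step 9
Reactants: 15 (3R,6R)-2-methyl-6-[(1S)-4-methylcyclohex-3-en-1-yl]-6-(triethylsilyloxy)hept-1-en-3-ol
Product: 16 (3R,6R)-3-(tert-butyldimethylsilyloxy)-2-methyl-6-[(1S)-4-methylcyclohex-3-en-1-yl]-6-(triethylsilyloxy)hept-1-ene
Conditions: TBSCl, imidazole, DMF, rt
Reagents that add atoms: tert-butyldimethylsilyl chloride, CC(C)(C)[Si](C)(C)Cl
Why: Standard silylation of the secondary allylic alcohol masks the C10 hydroxyl so that it cannot be chlorinated or ionised during the halogenation steps, with a group that falls in the same final fluoride treatment as the triethylsilyl ether.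

Step 10
Reactants: 16 (3R,6R)-3-(tert-butyldimethylsilyloxy)-2-methyl-6-[(1S)-4-methylcyclohex-3-en-1-yl]-6-(triethylsilyloxy)hept-1-ene
Product: 17 (1S,4S,6R)-4-[(2R,5R)-5-(tert-butyldimethylsilyloxy)-6-methyl-2-(triethylsilyloxy)hept-6-en-2-yl]-1-methyl-7-oxabicyclo[4.1.0]heptane
Conditions: D-fructose-derived Shi ketone (30 mol %), KHSO5 (as 2KHSO5·KHSO4·K2SO4), K2CO3, Bu4NHSO4 (cat.), MeCN/dimethoxymethane/aq. Na2B4O7 buffer, 0 °C
Reagents that add atoms: potassium peroxymonosulfate, [K+].[O-]S(=O)(=O)OO
Why: The same catalyst-controlled Shi epoxidation attacks the trisubstituted ring alkene in preference to the less nucleophilic 1,1-disubstituted isopropenyl group, and by analogy with 1-substituted cyclohexenes its spiro transition state should put the oxygen on the ring face opposite to the C1 side chain, giving the (4S,5R) epoxide where a peracid would show little facial preference.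

Step 11
Reactants: 17 (1S,4S,6R)-4-[(2R,5R)-5-(tert-butyldimethylsilyloxy)-6-methyl-2-(triethylsilyloxy)hept-6-en-2-yl]-1-methyl-7-oxabicyclo[4.1.0]heptane
Product: 18 (1R,2R,5S)-2-bromo-5-[(2R,5R)-5-(tert-butyldimethylsilyloxy)-6-methyl-2-(triethylsilyloxy)hept-6-en-2-yl]-2-methylcyclohexan-1-ol
Conditions: LiBr, AcOH, THF, 0 °C to rt
Reagents that add atoms: lithium bromide, [Li+].[Br-]
Why: Acid-promoted halide opening of the trisubstituted epoxide takes place at the tertiary carbon C4 with inversion, and with the side chain equatorial this Markovnikov attack is also the chair-like trans-diaxial (Fürst–Plattner) mode, so bromide enters C4 on the face of the side chain and the C5 hydroxyl is left axial on the opposite face.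

Step 12
Reactants: 18 (1R,2R,5S)-2-bromo-5-[(2R,5R)-5-(tert-butyldimethylsilyloxy)-6-methyl-2-(triethylsilyloxy)hept-6-en-2-yl]-2-methylcyclohexan-1-ol
Product: 21 tert-butyl({(3R,6R)-6-[(1S,3S,4S)-3-bromo-4-chloro-4-methylcyclohexyl]-2-methyl-6-(triethylsilyloxy)hept-1-en-3-yl}oxy)dimethylsilane, via alkoxyphosphonium chloride 19 (not isolated), via bromonium ion 20 (not isolated)
Conditions: Ph3P, NCS (premixed), CH2Cl2, 0 °C to rt
Reagents that add atoms: N-chlorosuccinimide, O=C1CCC(=O)N1Cl
Why: Appel-type activation of the axial C5 hydroxyl is followed by anchimeric displacement by the antiperiplanar C4 bromine, and the unsymmetrical bromonium ion thus formed on the face of the side chain should be opened by chloride at its tertiary, more cationic carbon C4 from the opposite face (Markovnikov opening with overall 1,2-bromine shift), which sets C4 (S) and C5 (S) with the two halogens trans.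

Step 13
Reactants: 21 tert-butyl({(3R,6R)-6-[(1S,3S,4S)-3-bromo-4-chloro-4-methylcyclohexyl]-2-methyl-6-(triethylsilyloxy)hept-1-en-3-yl}oxy)dimethylsilane
Product: 22 (3R,6R)-6-[(1S,3S,4S)-3-bromo-4-chloro-4-methylcyclohexyl]-2-methylhept-1-ene-3,6-diol
Conditions: HF·pyridine, pyridine, THF, 0 °C to rt
Reagents that add atoms: none
Why: Buffered hydrogen fluoride cleaves both silyl ethers by Si–F bond formation under non-basic, weakly acidic conditions that should neither eliminate the vicinal halides nor ionise the allylic alcohol, so all five stereocentres are carried into the target unchanged.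

Compound list
1 | (R)-(−)-linalool, (3R)-3,7-dimethylocta-1,6-dien-3-ol | C=C[C@](C)(O)CCC=C(C)C | starting material
2 | (3R)-3,7-dimethyl-3-(triethylsilyloxy)octa-1,6-diene | C=C[C@](C)(O[Si](CC)(CC)CC)CCC=C(C)C | intermediate
3 | 9-[(3S)-3,7-dimethyl-3-(triethylsilyloxy)oct-6-en-1-yl]-9-borabicyclo[3.3.1]nonane (same spatial arrangement at C7 as in 2; the descriptor changes because boron ranks below carbon) | CC(C)=CCC[C@@](C)(O[Si](CC)(CC)CC)CCB1C2CCCC1CCC2 | intermediate
4 | (3R)-3,7-dimethyl-3-(triethylsilyloxy)oct-6-en-1-ol | CC(C)=CCC[C@@](C)(O[Si](CC)(CC)CC)CCO | intermediate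
5 | (3R)-3,7-dimethyl-3-(triethylsilyloxy)oct-6-enal | CC(C)=CCC[C@@](C)(O[Si](CC)(CC)CC)CC=O | intermediate
6 | methyl vinyl ketone (but-3-en-2-one) | CC(=O)C=C | starting material
7 | (2R,3R)-3,7-dimethyl-2-(3-oxobutyl)-3-(triethylsilyloxy)oct-6-enal | CC(C)=CCC[C@@](C)(O[Si](CC)(CC)CC)[C@H](C=O)CCC(C)=O | intermediate
8 | (4S)-3-hydroxy-4-[(2R)-6-methyl-2-(triethylsilyloxy)hept-5-en-2-yl]cyclohexan-1-one (either configuration at the carbinol carbon C6, which is lost on dehydration) | CC(C)=CCC[C@@](C)(O[Si](CC)(CC)CC)[C@H]1CCC(=O)CC1O | intermediate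
9 | (4S)-4-[(2R)-6-methyl-2-(triethylsilyloxy)hept-5-en-2-yl]cyclohex-2-en-1-one | CC(C)=CCC[C@@](C)(O[Si](CC)(CC)CC)[C@H]1CCC(=O)C=C1 | intermediate
10 | (4S)-4-{(2R)-4-[(2R)-3,3-dimethyloxiran-2-yl]-2-(triethylsilyloxy)butan-2-yl}cyclohex-2-en-1-one | CC1(C)O[C@@H]1CC[C@@](C)(O[Si](CC)(CC)CC)[C@H]1CCC(=O)C=C1 | intermediate
11 | lithium (4S)-4-{(2R)-4-[(2R)-3,3-dimethyloxiran-2-yl]-2-(triethylsilyloxy)butan-2-yl}cyclohex-1-en-1-olate | CC1(C)O[C@@H]1CC[C@@](C)(O[Si](CC)(CC)CC)[C@H]1CCC([O-])=CC1.[Li+] | intermediate
12 | (4S)-4-{(2R)-4-[(2R)-3,3-dimethyloxiran-2-yl]-2-(triethylsilyloxy)butan-2-yl}cyclohex-1-en-1-yl trifluoromethanesulfonate | CC1(C)O[C@@H]1CC[C@@](C)(O[Si](CC)(CC)CC)[C@H]1CCC(OS(=O)(=O)C(F)(F)F)=CC1 | intermediate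
13 | triethyl({(2R)-4-[(2R)-3,3-dimethyloxiran-2-yl]-2-[(1S)-4-methylcyclohex-3-en-1-yl]butan-2-yl}oxy)silane | CC1(C)O[C@@H]1CC[C@@](C)(O[Si](CC)(CC)CC)[C@H]1CCC(C)=CC1 | intermediate
14 | diethylaluminium alkoxide of 15 (O–AlEt2 on C10) | C=C(C)[C@H](O[Al](CC)CC)CC[C@@](C)(O[Si](CC)(CC)CC)[C@H]1CCC(C)=CC1 | intermediate
15 | (3R,6R)-2-methyl-6-[(1S)-4-methylcyclohex-3-en-1-yl]-6-(triethylsilyloxy)hept-1-en-3-ol | C=C(C)[C@H](O)CC[C@@](C)(O[Si](CC)(CC)CC)[C@H]1CCC(C)=CC1 | intermediate
16 | (3R,6R)-3-(tert-butyldimethylsilyloxy)-2-methyl-6-[(1S)-4-methylcyclohex-3-en-1-yl]-6-(triethylsilyloxy)hept-1-ene | C=C(C)[C@H](O[Si](C)(C)C(C)(C)C)CC[C@@](C)(O[Si](CC)(CC)CC)[C@H]1CCC(C)=CC1 | intermediate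
17 | (1S,4S,6R)-4-[(2R,5R)-5-(tert-butyldimethylsilyloxy)-6-methyl-2-(triethylsilyloxy)hept-6-en-2-yl]-1-methyl-7-oxabicyclo[4.1.0]heptane (epoxide oxygen on the ring face opposite to the side chain) | C=C(C)[C@H](O[Si](C)(C)C(C)(C)C)CC[C@@](C)(O[Si](CC)(CC)CC)[C@H]1CC[C@]2(C)O[C@@H]2C1 | intermediate
18 | (1R,2R,5S)-2-bromo-5-[(2R,5R)-5-(tert-butyldimethylsilyloxy)-6-methyl-2-(triethylsilyloxy)hept-6-en-2-yl]-2-methylcyclohexan-1-ol (C4–Br cis and C5–OH trans to the side chain) | C=C(C)[C@H](O[Si](C)(C)C(C)(C)C)CC[C@@](C)(O[Si](CC)(CC)CC)[C@H]1CC[C@@](C)(Br)[C@H](O)C1 | intermediate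
19 | O-triphenylphosphonium chloride of 18 (P–O bond at C5) | C=C(C)[C@H](O[Si](C)(C)C(C)(C)C)CC[C@@](C)(O[Si](CC)(CC)CC)[C@H]1CC[C@@](C)(Br)[C@H](O[P+](c2ccccc2)(c2ccccc2)c2ccccc2)C1.[Cl-] | intermediate
20 | bromonium ion bridging C4 and C5 on the ring face of the side chain, chloride salt | C=C(C)[C@H](O[Si](C)(C)C(C)(C)C)CC[C@@](C)(O[Si](CC)(CC)CC)[C@H]1CC[C@@]2(C)[Br+][C@H]2C1.[Cl-] | intermediate
21 | tert-butyl({(3R,6R)-6-[(1S,3S,4S)-3-bromo-4-chloro-4-methylcyclohexyl]-2-methyl-6-(triethylsilyloxy)hept-1-en-3-yl}oxy)dimethylsilane | C=C(C)[C@H](O[Si](C)(C)C(C)(C)C)CC[C@@](C)(O[Si](CC)(CC)CC)[C@H]1CC[C@](C)(Cl)[C@@H](Br)C1 | intermediate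
22 | (3R,6R)-6-[(1S,3S,4S)-3-bromo-4-chloro-4-methylcyclohexyl]-2-methylhept-1-ene-3,6-diol | C=C(C)[C@H](O)CC[C@@](C)(O)[C@H]1CC[C@](C)(Cl)[C@@H](Br)C1 | target

Total step count: 13. Longest linear sequence: 13 steps, from 1 to 22.

Steps most likely to fail

1. Step 4. Enamine formation may be sluggish because the β-carbon of the aldehyde is fully substituted. Triethylsilanol may be lost from the enamine or from 7 by β-elimination. Facial discrimination may be insufficient if the C7 centre works against the catalyst. C1 may epimerise during the basic ring closure.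
Fallback (auxiliary control in place of catalyst control): the fallback sets out from aldehyde 5. Condensation with (S)-1-amino-2-(methoxymethyl)pyrrolidine gives the SAMP hydrazone F1. Deprotonation with LiN(i-Pr)2 in THF at −78 °C and alkylation of the azaenolate with 2-(2-iodoethyl)-2-methyl-1,3-dioxolane should give the C1-alkylated hydrazone F2; by the established azaenolate model the auxiliary directs the electrophile to the face that corresponds to (2R) in 7. Aqueous oxalic acid/ether cleaves the hydrazone without ozone, so the alkene stays, and gives the acetal aldehyde F3. Pyridinium p-toluenesulfonate in wet acetone removes the dioxolane and returns to keto aldehyde 7, which is closed to 9 with LiOH in i-PrOH as in step 4.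

2. Step 12. Chloride may return to C5 of the bromonium ion, which is the chair-like trans-diaxial mode of opening, so that chlorine replaces the hydroxyl with retention and no bromine shift occurs. The ion may also lose a proton to give an allylic bromide, or pass its bromine to the isopropenyl alkene.
Fallback (thermodynamic halogen interchange in place of kinetic opening): the fallback sets out from bromohydrin 18. The chlorination is run to the trans-diaxial 4-bromo-5-chloro regioisomer F4, which is then heated in a polar aprotic solvent (MeCN or sulfolane, 80–120 °C). The known 1,2-interchange of vicinal trans-diaxial dihalides, in which each halogen moves to the neighbouring carbon on its own ring face (as in the mutarotation of 5,6-dihalo steroids), leads from F4 to the diequatorial tertiary chloride 21. Compound 21 is separated, recovered F4 is resubjected, and the route continues from 21 with step 13.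

3. Step 10. Oxygen transfer to the 1-methylcyclohexene-type alkene may show insufficient facial selectivity, since the remote C1 substituent gives the substrate no bias of its own. The isopropenyl group may be oxidised in competition.
Fallback (selection in the ring opening in place of selection in the epoxidation): the fallback sets out from 16. Buffered m-chloroperbenzoic acid in CH2Cl2 at 0 °C gives 17 together with its ring-epoxide diastereomer F5. The mixture is taken into the LiBr/AcOH opening of step 11, where 17 reacts through the chair-like transition state at the tertiary carbon. F5 can open only at the secondary carbon or through a non-chair path and should be much slower, which is the known kinetic differentiation of the cis and trans oxides of 4-substituted 1-methylcyclohexenes. Unchanged F5 is removed by chromatography and the route is rejoined at bromohydrin 18.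

Further compounds
F1 | step 4 | (E)-SAMP hydrazone of 5, N-[(2S)-2-(methoxymethyl)pyrrolidin-1-yl]imine of (3R)-3,7-dimethyl-3-(triethylsilyloxy)oct-6-enal | CC(C)=CCC[C@@](C)(O[Si](CC)(CC)CC)C/C=N/N1CCC[C@H]1COC
F2 | step 4 | (E)-SAMP hydrazone of (2R,3R)-3,7-dimethyl-2-[2-(2-methyl-1,3-dioxolan-2-yl)ethyl]-3-(triethylsilyloxy)oct-6-enal | CC(C)=CCC[C@@](C)(O[Si](CC)(CC)CC)[C@H](/C=N/N1CCC[C@H]1COC)CCC1(C)OCCO1
F3 | step 4 | (2R,3R)-3,7-dimethyl-2-[2-(2-methyl-1,3-dioxolan-2-yl)ethyl]-3-(triethylsilyloxy)oct-6-enal | CC(C)=CCC[C@@](C)(O[Si](CC)(CC)CC)[C@H](C=O)CCC1(C)OCCO1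
F4 | step 12 | tert-butyl({(3R,6R)-6-[(1S,3R,4R)-4-bromo-3-chloro-4-methylcyclohexyl]-2-methyl-6-(triethylsilyloxy)hept-1-en-3-yl}oxy)dimethylsilane | C=C(C)[C@H](O[Si](C)(C)C(C)(C)C)CC[C@@](C)(O[Si](CC)(CC)CC)[C@H]1CC[C@@](C)(Br)[C@H](Cl)C1
F5 | step 10 | (1R,4S,6S)-4-[(2R,5R)-5-(tert-butyldimethylsilyloxy)-6-methyl-2-(triethylsilyloxy)hept-6-en-2-yl]-1-methyl-7-oxabicyclo[4.1.0]heptane (epoxide oxygen on the ring face of the side chain) | C=C(C)[C@H](O[Si](C)(C)C(C)(C)C)CC[C@@](C)(O[Si](CC)(CC)CC)[C@H]1CC[C@@]2(C)O[C@H]2C1
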